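Monday's run and Wednesday's differ in their charge of E, and Wednesday's flask is the one asked about at 20 h.

in all of them: G 0.050 M

| charge | E | remark | time |
|---|---|---|---|
| Wednesday's | 0.055 M | the very flask that is asked about, followed so far |  |
| Monday's | 0.037 M | run made earlier |  |
| flask | 0.0550 M |  | 20 h |

| run | time / h | D / % | Z / % |
|---|---|---|---|
| Wednesday's | 0.500 | 2.7 | 0.3 |
| Wednesday's | 0.833 | 3.7 | 0.2 |
| Wednesday's | 1.33 | 5.8 | 0.4 |
| Wednesday's | 2.00 | 7.6 | 0 |
| Wednesday's | 4.00 | 12.2 | 0.3 |
| Wednesday's | 6.00 | 14.6 | 0.3 |
| Monday's | 1.50 | 4.6 | 0 |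
| Monday's | 2.50 | 5.7 | 0.2 |
| Monday's | 4.00 | 7.9 | 0 |
| Monday's | 8.00 | 11.2 | 0 |
| Monday's | 12.0 | 13.7 | 0 |
| Monday's | 20.0 | 16.5 | 0.6 |

(readings scatter by 0.3 percentage points)

- D is meant together with its Z
- solid, in amounts per volume of the solution: G
- the analysis behind the earlier runs scatters by 0.3 percentage points, standard deviation
- steps under discussion: G <-> X; X + E -> D; E <-> J; D <-> L; E + D <-> Z
- at the start none of G is in solution
- X means what is dissolved; the solid is not counted in it

* the D and Z together standing at 20 h, as a percentage of the G charged
* concentration of X in solution at 20 h, in percent of saturation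

I took the formation of D as pseudo-first-order in E, with the rate equal to the charge of E times a function of time common to both runs. Integrating that rate gives D and Z at a given time as the charge of E times one number, which I call the yield per charge of E. I read it from Monday's run at 20.0 h: 4.46 M⁻¹. At 4.00 h the same number read 2.22 M⁻¹ on Wednesday and 2.14 M⁻¹ on Monday; scaled by the charges of E, those two readings stood 0.46 percentage points apart, each scattering by 0.3 points.

Monday's gain per hour was smaller from 12.0 h to 20.0 h than from 4.00 h to 8.00 h, and my bracket assumed that fall in both runs. I started from Wednesday's 14.6% at 6.00 h. As a lower bound I added Monday's gain over the shorter stretch from 8.00 h to 20.0 h, unscaled, which gave 19.9%. As an upper bound I added Monday's gain over the longer stretch from 4.00 h, scaled by the ratio of the charges of E, 1.49, which gave 27.4%. Inside it I committed to the yield per charge times 0.0550 M, which is 24.5%. Neither run reads X, so I reckoned no figure for it.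

The forecast, holding that “X should sit just below saturation”, gave 97% of saturation and 26% for D and Z, which is inside my bracket and above my figure.

The flask gave 23.6%, with X at 87.3% of saturation.

    G ⇌ X, rate k1*(cs1 - [X]) while solid is left; crystals form when [X] > cs1 (solubility = 21.0 mM, k = 0.0160 min⁻¹)
    X + E → D (k = 0.530 M⁻¹ min⁻¹)
    E ⇌ J (K = 11.0, k = 0.0480 min⁻¹)
    D ⇌ L (K = 2.40, k = 0.00400 min⁻¹)
    E + D ⇌ Z, settled at all times (K = 7.30 M⁻¹)

Wednesday's flask had a yield per charge of E of 4.29 M⁻¹; its 23.6% lay inside the bracket, and my figure stood 0.9 points high. I applied the same yield per charge to the neighbouring flask, which differs in holding 0.014 M of E, and got 6.24%. That flask gave 6.17% of D and Z at 20 h, with 10.6% as L and 41.8% still standing as solid G.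

(The data are simulated from invented constants; noise was put on by code.)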